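One equivalent of reagent carries substrate as far as target, and a second carries that target on to over-reaction product. Full over-reaction therefore costs 2 equivalents, and this flask holds fewer: 1.50 equiv.

- Saturday's: substrate 0.80 M; reagent 1.5 equiv; the very flask that is asked about, followed so far
- flask: substrate 0.80 M; reagent 1.50 equiv; time 4.0 min

Saturday's run (percent of the substrate charged)

| time / s | target / % | isomer of the product A / % |
|---|---|---|
| 10.0 | 28.0 | 2.3 |
| 15.0 | 26.9 | 3.1 |
| 25.0 | 21.8 | 4.5 |
| 30.0 | 19.8 | 5.3 |
| 40.0 | 16.9 | 5.6 |
| 50.0 | 14.6 | 6.4 |

(scatter of a reading: 0.3 percentage points)

1. share of target in target plus isomer of the product A at 0.20 s
2. share of target in target plus isomer of the product A at 6.0 s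
3. share of target in target plus isomer of the product A at 4.0 min

- percent here means substrate units held: one side product counts as two
- steps thought possible: target <-> isomer of the product B; substrate + reagent -> target; substrate + target -> side product; reagent + target -> over-reaction product; substrate <-> other conformer; reagent + other conformer -> isomer of the product A

Two chemists dispute the late share. The first freezes reagent and treats the loss of target as pseudo-first-order. Saturday's readings give a constant k = 0.0163 /s, the logarithmic fall of target per second. Carried to 4.0 min, k leaves 0.662% of target. The forecast belongs to this side: 99.2%, 95% and 14%, with target at 1 to 2 percent, “slightly more than pure exponential decay gives because reagent is depleting”.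

The second chemist freezes the reagent ledger instead. Let W, the reagent shortfall, be 2 equivalents minus the equivalents charged, in percent of the substrate charged: W = 50.0%. Each percent of target, isomer of the product B or isomer of the product A saves one unit of reagent against full over-reaction. Each percent of side product saves 1.5 units, and each percent of substrate or other conformer saves 2 units. Hence target plus isomer of the product B equals W, minus isomer of the product A, minus 1.5 times side product, minus 2 times substrate and other conformer together, plus unspent reagent. This gives no figure for the share, since side product and reagent are unread. It does say that a charge below 2 equivalents is drawn down as target is lost, so this chemist doubts a frozen k and expects a share above the forecast's.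

The flask gives 99.8%, 95.0% and 47.0%.

    target ⇌ isomer of the product B (K = 1.30, k = 0.0260 /s)
    substrate + reagent → target (k = 0.0750 /M/s)
    substrate + target → side product (k = 0.0440 /M/s)
    reagent + target → over-reaction product (k = 0.0620 /M/s)
    substrate ⇌ other conformer (K = 2.30, k = 0.00460 /s)
    reagent + other conformer → isomer of the product A (k = 0.370 /M/s)

The early shares agree with the forecast, and the late one parts from it: at 4.00 min this flask holds 7.03% of target, not 0.662%, with 7.39% of its reagent left. Filled with this flask's amounts at that time, the ledger with W reads 17.4% for target plus isomer of the product B. The first view has its region at 2.50 equiv, where W becomes a surplus of 50.0%. That neighbouring flask keeps 30.6% of its reagent, and its share falls to 15.1%, with target at 0.687%.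

The numbers in the tables come from a simulation for substances that don't exist; scatter was added.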